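**Retrosynthetic overview**
- Feature: in the benzene ring the acetyl-bearing carbon and the carbon bearing the CH2–pyranone link are neighbours and come from the two sp carbons of a methyl ynone. The other four ring atoms (C–OH, C–OH, C–OMe, C–H, in that order) come from an oxygenated buta-1,3-diene whose ketene-acetal carbon carries one extra leaving group.
- Arene ⇒ ynone 11 + diene 16 by Diels–Alder addition and loss of methanol; the benzene ring is formed last.
- Ynone 11 ⇒ acetyl chloride + 3-propargyl-4-hydroxy-2-pyranone 9 ⇒ propargylmalonyl dichloride 7 + silyl enol ether 4; the pyranone ring is formed first and the stereocentre comes from (S)-pent-4-en-2-ol.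
- Diene 16 ⇒ methyl benzyloxyacetate. The three oxygens that end as free OH (pyranone 4-O, side-chain O, central arene O) are carried as benzyl ethers and freed in one BCl3 step.

Key step: step 12

Remark on the chemistry: 15 and 16 are used as E/Z mixtures and 17 as a mixture of epimers at its ketal carbon, because that carbon becomes aromatic and its geometry is lost.

**Route**

Step 1
Reactants: 1 (S)-pent-4-en-2-ol
Product: 2 (S)-4-(benzyloxy)pent-1-ene
Conditions: NaH, BnBr, Bu4NI (cat.), THF, 0 °C → rt
Reagents that add atoms: benzyl bromide, BrCc1ccccc1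
Why: Williamson etherification of the sodium alkoxide; the C–O bond at the stereocentre is not broken, so the (S) configuration of 1 is kept.

Step 2
Reactants: 2 (S)-4-(benzyloxy)pent-1-ene
Product: 3 (S)-4-(benzyloxy)pentan-2-one
Conditions: PdCl2 (10 mol%), CuCl, O2 (1 atm), DMF/H2O 7:1, rt
Reagents that add atoms: water, O (source of the carbonyl oxygen; O2 is the terminal oxidant)
Why: Tsuji–Wacker oxidation of a terminal alkene gives the methyl ketone by Markovnikov hydroxypalladation, and the benzyl ether and the β-stereocentre are untouched under these near-neutral conditions.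

Step 3
Reactants: 3 (S)-4-(benzyloxy)pentan-2-one
Product: 4 (S)-{[4-(benzyloxy)pent-1-en-2-yl]oxy}trimethylsilane
Conditions: LDA, THF, −78 °C; TMSCl, −78 → 0 °C; non-aqueous work-up
Reagents that add atoms: chlorotrimethylsilane, C[Si](C)(C)Cl
Why: Kinetic deprotonation of the methyl ketone at the methyl group and O-silylation (kinetic enolate trapping) give the terminal silyl enol ether; the carbon next to the stereocentre is not enolised, so β-elimination is avoided.

Step 4
Reactants: 5 diethyl 2-(prop-2-yn-1-yl)malonate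
Product: 6 2-(prop-2-yn-1-yl)malonic acid
Conditions: KOH, EtOH/H2O, rt; then aq. HCl, 0 °C
Reagents that add atoms: potassium hydroxide, [K+].[OH-]
Why: Saponification of the malonic diester; cold acidification keeps the malonic acid from decarboxylating.

Step 5
Reactants: 6 2-(prop-2-yn-1-yl)malonic acid
Product: 7 2-(prop-2-yn-1-yl)malonyl dichloride
Conditions: (COCl)2, DMF (cat.), CH2Cl2, 0 °C → rt; evaporate, use crude
Reagents that add atoms: oxalyl chloride, O=C(Cl)C(Cl)=O
Why: Acid chloride formation through the catalytic chloroiminium species; the by-products are gases, so the sensitive diacid chloride needs no purification.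

Step 6
Reactants: 4 (S)-{[4-(benzyloxy)pent-1-en-2-yl]oxy}trimethylsilane; 7 2-(prop-2-yn-1-yl)malonyl dichloride
Product: 9 6-[(2S)-2-(benzyloxy)propyl]-4-hydroxy-3-(prop-2-yn-1-yl)-2H-pyran-2-one, via diketo acid chloride 8 (not isolated)
Conditions: Et2O, −78 °C → rt
Reagents that add atoms: none
Why: Pyranone annulation of a silyl enol ether by a malonyl dichloride: C-acylation at the enol ether terminus gives 8, whose enol oxygen closes onto the second acid chloride, which puts the propargyl group at C3 and the side chain at C6; the benzyl ether tolerates the HCl set free.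

Step 7
Reactants: 9 6-[(2S)-2-(benzyloxy)propyl]-4-hydroxy-3-(prop-2-yn-1-yl)-2H-pyran-2-one
Product: 10 4-(benzyloxy)-6-[(2S)-2-(benzyloxy)propyl]-3-(prop-2-yn-1-yl)-2H-pyran-2-one
Conditions: BnOH, PPh3, DIAD, THF, 0 °C → rt
Reagents that add atoms: benzyl alcohol, OCc1ccccc1
Why: Mitsunobu etherification of the acidic 4-hydroxy-2-pyranone gives the 4-alkoxy-2-pyranone, which keeps the enol from protonating the diene in step 12 and from adding to the alkyne under Pd/Cu in step 8.

Step 8
Reactants: 10 4-(benzyloxy)-6-[(2S)-2-(benzyloxy)propyl]-3-(prop-2-yn-1-yl)-2H-pyran-2-one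
Product: 11 4-(benzyloxy)-6-[(2S)-2-(benzyloxy)propyl]-3-(4-oxopent-2-yn-1-yl)-2H-pyran-2-one
Conditions: AcCl (1.5 equiv), PdCl2(PPh3)2 (2 mol%), CuI (4 mol%), Et3N (1.1 equiv), THF, rt
Reagents that add atoms: acetyl chloride, CC(=O)Cl
Why: Acyl Sonogashira coupling of the terminal alkyne with the acid chloride gives the ynone; the amine is kept near one equivalent because the CH2 between pyranone and ynone can isomerise to the allene under base.

Step 9
Reactants: 12 methyl 2-(benzyloxy)acetate
Product: 13 methyl 2-(benzyloxy)-3-oxobutanoate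
Conditions: LDA (2 equiv), 12 (2 equiv), THF, −78 °C; AcCl (1 equiv), −78 °C; aq. HCl
Reagents that add atoms: acetyl chloride, CC(=O)Cl
Why: Crossed Claisen acylation of the lithium ester enolate by an acid chloride, with the second equivalent of enolate taking the acidic proton of the β-keto ester; −78 °C suppresses Wittig rearrangement of the α-benzyloxy enolate.

Step 10
Reactants: 13 methyl 2-(benzyloxy)-3-oxobutanoate
Product: 15 methyl 2-(benzyloxy)-3-methoxybut-2-enoate, via dimethyl ketal 14 (not isolated)
Conditions: HC(OMe)3, conc. H2SO4 (cat.), MeOH, rt; then distil, 120 °C (−MeOH)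
Reagents that add atoms: trimethyl orthoformate, COC(OC)OC
Why: Acid-catalysed ketalisation with the orthoformate and thermal loss of methanol is the standard conversion of a β-keto ester into its β-methoxy enoate (enol ether formation).

Step 11
Reactants: 15 methyl 2-(benzyloxy)-3-methoxybut-2-enoate
Product: 16 2-(benzyloxy)-1,3-dimethoxy-1-(trimethylsilyloxy)buta-1,3-diene
Conditions: LDA, THF, −78 °C; TMSCl, −78 °C → rt; non-aqueous work-up, used at once
Reagents that add atoms: chlorotrimethylsilane, C[Si](C)(C)Cl
Why: γ-Deprotonation of the β-alkoxy enoate and O-silylation of the dienolate give the vinylketene silyl acetal, the usual way to 1-alkoxy-1-silyloxy-3-alkoxybutadienes.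

Step 12
Reactants: 11 4-(benzyloxy)-6-[(2S)-2-(benzyloxy)propyl]-3-(4-oxopent-2-yn-1-yl)-2H-pyran-2-one; 16 2-(benzyloxy)-1,3-dimethoxy-1-(trimethylsilyloxy)buta-1,3-diene
Product: 18 3-{[2-acetyl-4-(benzyloxy)-3-hydroxy-5-methoxyphenyl]methyl}-4-(benzyloxy)-6-[(2S)-2-(benzyloxy)propyl]-2H-pyran-2-one, via cyclohexa-1,4-diene cycloadduct 17 (not isolated)
Conditions: 16 (3 equiv), toluene, 110 °C, sealed tube; then 1 M HCl, THF, rt
Reagents that add atoms: none
Why: Diene 16 is a vinylogous ketene acetal whose three donor oxygens make its CH2 terminus the nucleophilic end, and the ynone is most electrophilic at the alkyne carbon far from the ketone, so an asynchronous normal-demand Diels–Alder addition joins these two atoms first and then bonds the ketene-acetal carbon to the acetyl-bearing carbon. The closest known reaction type is the cycloaddition–aromatisation of 1-alkoxy-1-silyloxy-3-alkoxybutadienes with acetylenic ketones and esters to give polysubstituted phenols; the 2-benzyloxy group is one more donor on the same diene class. The benzene ring is closed by this intermolecular [4+2] addition (two C–C bonds, six-membered carbocycle 17) and becomes aromatic when dilute acid hydrolyses the silyl ketal, methanol leaves and the cyclohexadienone tautomerises to the phenol, which is held by a hydrogen bond to the acetyl group. No lasting stereocentre is made, since the ketal carbon of 17 turns aromatic, and the remote (S) carbinol centre is not touched. The selectivity needed is regiochemical (CH2 terminus to the carbon bearing the pyranonylmethyl group) and is secured by the single acetyl group polarising the alkyne in the sense that matches the diene; the enol-ether and enol-lactone C=C bonds of the pyranone are too electron-rich to compete as dienophiles.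

Step 13
Reactants: 18 3-{[2-acetyl-4-(benzyloxy)-3-hydroxy-5-methoxyphenyl]methyl}-4-(benzyloxy)-6-[(2S)-2-(benzyloxy)propyl]-2H-pyran-2-one
Product: 19 penicanesin D, 3-[(2-acetyl-3,4-dihydroxy-5-methoxyphenyl)methyl]-4-hydroxy-6-[(2S)-2-hydroxypropyl]-2H-pyran-2-one
Conditions: BCl3 (1 M in CH2Cl2, 6 equiv), C6HMe5 (6 equiv), CH2Cl2, −78 → 0 °C; then MeOH, H2O
Reagents that add atoms: none
Why: Lewis-acid debenzylation with BCl3 and pentamethylbenzene as a non-basic cation scavenger cleaves the aryl, enol and secondary alkyl benzyl ethers at low temperature; the one methyl ether should survive because its cleavage needs higher temperature and the neighbouring catechol is tied up as a weakly Lewis-acidic cyclic borate, and no C–O bond at the stereocentre is broken.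

**Compound list**
1 | (S)-pent-4-en-2-ol | C=CC[C@H](C)O | starting material
2 | (S)-4-(benzyloxy)pent-1-ene | C=CC[C@H](C)OCc1ccccc1 | intermediate
3 | (S)-4-(benzyloxy)pentan-2-one | CC(=O)C[C@H](C)OCc1ccccc1 | intermediate
4 | (S)-{[4-(benzyloxy)pent-1-en-2-yl]oxy}trimethylsilane | C=C(O[Si](C)(C)C)C[C@H](C)OCc1ccccc1 | intermediate
5 | diethyl 2-(prop-2-yn-1-yl)malonate | CCOC(=O)C(CC#C)C(=O)OCC | starting material
6 | 2-(prop-2-yn-1-yl)malonic acid | OC(=O)C(CC#C)C(=O)O | intermediate
7 | 2-(prop-2-yn-1-yl)malonyl dichloride | ClC(=O)C(CC#C)C(=O)Cl | intermediate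
8 | (7S)-7-(benzyloxy)-3,5-dioxo-2-(prop-2-yn-1-yl)octanoyl chloride | C#CCC(C(=O)Cl)C(=O)CC(=O)C[C@H](C)OCc1ccccc1 | intermediate (not isolated)
9 | 6-[(2S)-2-(benzyloxy)propyl]-4-hydroxy-3-(prop-2-yn-1-yl)-2H-pyran-2-one | C#CCc1c(O)cc(C[C@H](C)OCc2ccccc2)oc1=O | intermediate
10 | 4-(benzyloxy)-6-[(2S)-2-(benzyloxy)propyl]-3-(prop-2-yn-1-yl)-2H-pyran-2-one | C#CCc1c(OCc2ccccc2)cc(C[C@H](C)OCc2ccccc2)oc1=O | intermediate
11 | 4-(benzyloxy)-6-[(2S)-2-(benzyloxy)propyl]-3-(4-oxopent-2-yn-1-yl)-2H-pyran-2-one | CC(=O)C#CCc1c(OCc2ccccc2)cc(C[C@H](C)OCc2ccccc2)oc1=O | intermediate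
12 | methyl 2-(benzyloxy)acetate | COC(=O)COCc1ccccc1 | starting material
13 | methyl 2-(benzyloxy)-3-oxobutanoate | COC(=O)C(OCc1ccccc1)C(C)=O | intermediate
14 | methyl 2-(benzyloxy)-3,3-dimethoxybutanoate | COC(=O)C(OCc1ccccc1)C(C)(OC)OC | intermediate (not isolated)
15 | methyl 2-(benzyloxy)-3-methoxybut-2-enoate (E/Z mixture) | COC(=O)C(OCc1ccccc1)=C(C)OC | intermediate
16 | 2-(benzyloxy)-1,3-dimethoxy-1-(trimethylsilyloxy)buta-1,3-diene | C=C(OC)C(OCc1ccccc1)=C(OC)O[Si](C)(C)C | intermediate
17 | 3-{[2-acetyl-4-(benzyloxy)-3,5-dimethoxy-3-(trimethylsilyloxy)cyclohexa-1,4-dien-1-yl]methyl}-4-(benzyloxy)-6-[(2S)-2-(benzyloxy)propyl]-2H-pyran-2-one | CC(=O)C1=C(Cc2c(OCc3ccccc3)cc(C[C@H](C)OCc3ccccc3)oc2=O)CC(OC)=C(OCc2ccccc2)C1(OC)O[Si](C)(C)C | intermediate (not isolated)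
18 | 3-{[2-acetyl-4-(benzyloxy)-3-hydroxy-5-methoxyphenyl]methyl}-4-(benzyloxy)-6-[(2S)-2-(benzyloxy)propyl]-2H-pyran-2-one | COc1cc(Cc2c(OCc3ccccc3)cc(C[C@H](C)OCc3ccccc3)oc2=O)c(C(C)=O)c(O)c1OCc1ccccc1 | intermediate
19 | penicanesin D | COc1cc(Cc2c(O)cc(C[C@H](C)O)oc2=O)c(C(C)=O)c(O)c1O | target

**Step count**
Total: 13 steps. Longest linear sequence: 8 steps (1, 2, 3, 6, 7, 8, 12, 13).

**Steps most likely to fail**

Step 12. The β-substituted ynone may add more slowly than the tetra-oxygenated diene decomposes or transfers its silyl group. The first bond may also form at the acetyl-bearing alkyne carbon, or the adduct may lose silanol instead of methanol. The fallback sets out from 4 and returns at 19; it uses known reactions only and takes the arene from a commercial benzaldehyde instead of building it.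
- Silyl enol ether 4 is annulated with unsubstituted malonyl dichloride (Et2O, −78 °C → rt) to 6-[(2S)-2-(benzyloxy)propyl]-4-hydroxy-2H-pyran-2-one F1.
- Proline-catalysed Knoevenagel condensation of F1 with commercial 2-bromo-3,4,5-trimethoxybenzaldehyde, with reduction in the same flask by diethyl 1,4-dihydro-2,6-dimethylpyridine-3,5-dicarboxylate (Hantzsch ester), would give 3-[(2-bromo-3,4,5-trimethoxyphenyl)methyl]-6-[(2S)-2-(benzyloxy)propyl]-4-hydroxy-2H-pyran-2-one F2.
- Stille coupling with tributyl(1-ethoxyvinyl)stannane (Pd(PPh3)4, toluene, 100 °C) and dilute HCl would give 3-[(2-acetyl-3,4,5-trimethoxyphenyl)methyl]-6-[(2S)-2-(benzyloxy)propyl]-4-hydroxy-2H-pyran-2-one F3.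
- BCl3 with pentamethylbenzene (CH2Cl2, −78 °C → rt) removes the benzyl ether, the methyl ether chelated to the acetyl group and then its neighbour through the aryl borate, to give 19.

Step 11. The lithium amide may attack the benzylic ether CH2 or the ester instead of the γ-methyl group, or the diene may hydrolyse during isolation. The fallback sets out from 13 and returns at 18.
- Double soft enolisation of β-keto ester 13 with TMSOTf/Et3N (Et2O, 0 °C) should give the bis-silyl diene 2-(benzyloxy)-1-methoxy-1,3-bis(trimethylsilyloxy)buta-1,3-diene F4 without a strong base.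
- Cycloaddition of F4 with 11 under the conditions of step 12 and acid work-up would give 3-{[2-acetyl-4-(benzyloxy)-3,5-dihydroxyphenyl]methyl}-4-(benzyloxy)-6-[(2S)-2-(benzyloxy)propyl]-2H-pyran-2-one F5.
- Methylation with MeI (1 equiv) and K2CO3 in acetone should take place at the 5-hydroxyl, because the 3-hydroxyl is locked in a hydrogen bond to the acetyl group, and give 18.

Step 8. Triethylamine may shift the ynone into the allenyl ketone by deprotonating the CH2 group between pyranone and alkyne, and acetyl chloride may be lost as ketene. An allenyl ketone would, in principle, lead to the same arene in step 12 after double-bond migration, but it is prone to oligomerise. The fallback sets out from 10 and returns at 11.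
- Stannylation of the alkyne with Bu3SnOMe (neat, 60 °C, methanol removed under vacuum) would give tributyl{3-[4-(benzyloxy)-6-[(2S)-2-(benzyloxy)propyl]-2-oxo-2H-pyran-3-yl]prop-1-yn-1-yl}stannane F6.
- Amine-free Stille acylation of F6 with acetyl chloride (PdCl2(PPh3)2, 1,2-dichloroethane, 60 °C) gives 11.

**Further compounds**
F1 | step 12 | 6-[(2S)-2-(benzyloxy)propyl]-4-hydroxy-2H-pyran-2-one | O=c1cc(O)cc(C[C@H](C)OCc2ccccc2)o1
F2 | step 12 | 3-[(2-bromo-3,4,5-trimethoxyphenyl)methyl]-6-[(2S)-2-(benzyloxy)propyl]-4-hydroxy-2H-pyran-2-one | COc1cc(Cc2c(O)cc(C[C@H](C)OCc3ccccc3)oc2=O)c(Br)c(OC)c1OC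
F3 | step 12 | 3-[(2-acetyl-3,4,5-trimethoxyphenyl)methyl]-6-[(2S)-2-(benzyloxy)propyl]-4-hydroxy-2H-pyran-2-one | COc1cc(Cc2c(O)cc(C[C@H](C)OCc3ccccc3)oc2=O)c(C(C)=O)c(OC)c1OC
F4 | step 11 | 2-(benzyloxy)-1-methoxy-1,3-bis(trimethylsilyloxy)buta-1,3-diene | C=C(O[Si](C)(C)C)C(OCc1ccccc1)=C(OC)O[Si](C)(C)C
F5 | step 11 | 3-{[2-acetyl-4-(benzyloxy)-3,5-dihydroxyphenyl]methyl}-4-(benzyloxy)-6-[(2S)-2-(benzyloxy)propyl]-2H-pyran-2-one | CC(=O)c1c(O)c(OCc2ccccc2)c(O)cc1Cc1c(OCc2ccccc2)cc(C[C@H](C)OCc2ccccc2)oc1=O
F6 | step 8 | tributyl{3-[4-(benzyloxy)-6-[(2S)-2-(benzyloxy)propyl]-2-oxo-2H-pyran-3-yl]prop-1-yn-1-yl}stannane | CCCC[Sn](CCCC)(CCCC)C#CCc1c(OCc2ccccc2)cc(C[C@H](C)OCc2ccccc2)oc1=O
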